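The six benzyl ethers come off last. Before that, the two C3′–C3a′ and the two O1′–C2′ bonds of the dihydrobenzofurans are cut together. This opens both furans and both eight-membered rings to an open-chain hexaarylbutane with two (E)-styryl arms, which is then cut at the two C1/C4–ring B bonds and finally at the central C2–C3 bond.
Enabling feature: in each dihydrobenzofuran, O1′, C7a′ and C3a′ are a hydroxyl oxygen, its carbon and the adjacent ortho carbon of a resorcinol ring (ring C). C2′–C3′ is a former stilbene C=C with a 4-hydroxyphenyl ring (ring D) on C2′, and the C3′–C3a′ bond is also a member of an eight-membered ring (C3′, two carbons of ring B, butane C1–C2–C3, two carbons of ring C).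
Forward: ring C (as its bis-tosylate) and ring A are joined to a deoxybenzoin, which is dimerised at C2–C3. After reduction, both benzylic carbons are arylated with a preformed stilbene (rings B and D), and saponification frees only rings C and D. One laccase/O2 oxidation then closes the two eight-membered rings followed by the two furans, and hydrogenolysis ends the route.
Stereochemistry: only relative control is needed. C2/C3 come from base equilibration and crystallisation of the meso diketone, C1/C4 from Felkin–Anh-type Friedel–Crafts attack, C3′ from the tether and C2′ from the trans-selective oxa-Michael closure in the key step.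

Key step: step 9

Remark on the chemistry: exchanging the two halves of the target (C1↔C4, C2↔C3, one furan↔the other) inverts every stereocentre. The given structure is therefore a meso compound with an inversion centre and has no enantiomer, so "single enantiomer" is read as this single achiral diastereomer.
Labels: butane C1–C4. Ring A is the 4-oxyphenyl on C1/C4, ring B the resorcinol-type ring on C1/C4, ring C the resorcinol ring on C2/C3, and ring D the 4-oxyphenyl of the styryl arm. Primed locants refer to the dihydrobenzofuran. Methyl ethers are avoided because their late removal with BBr3 endangers both the stilbenes and the 2-aryl-dihydrobenzofurans.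

Step 1
Reactants: 1 5-bromoresorcinol
Product: 2 5-bromo-1,3-phenylene bis(4-methylbenzenesulfonate)
Conditions: TsCl (2.2 equiv), Et3N, DMAP (cat.), CH2Cl2, 0 °C → rt
Reagents that add atoms: 4-toluenesulfonyl chloride, Cc1ccc(cc1)S(=O)(=O)Cl
Why: O-sulfonylation of a phenol is routine, and the two tosylates make the future ring C non-nucleophilic, which is needed up to step 7.

Step 2
Reactants: 2 5-bromo-1,3-phenylene bis(4-methylbenzenesulfonate); 3 4′-benzyloxyacetophenone
Product: 4 1-[4-(benzyloxy)phenyl]-2-[3,5-bis(tosyloxy)phenyl]ethanone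
Conditions: Pd2(dba)3 (1 mol %), Xantphos (2.5 mol %), K3PO4, toluene, 80 °C
Reagents that add atoms: none
Why: Pd-catalysed ketone α-arylation (Buchwald–Hartwig type) with a phosphate base should engage only the C–Br bond, because aryl tosylates need far more electron-rich ligands, and the more acidic monoarylated ketone rests as its enolate and is not arylated twice.

Step 3
Reactants: 4 1-[4-(benzyloxy)phenyl]-2-[3,5-bis(tosyloxy)phenyl]ethanone (two molecules)
Product: 8 meso-(2R,3S)-1,4-bis[4-(benzyloxy)phenyl]-2,3-bis[3,5-bis(tosyloxy)phenyl]butane-1,4-dione, via sodium enolate 5 (not isolated), via α-iodo ketone 6 (not isolated), via dl/meso diketone mixture 7 (not isolated)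
Conditions: NaHMDS (1.0 equiv), THF, −78 °C; I2 (0.5 equiv), −78 °C → rt; crude: DBU (cat.), EtOH–toluene, reflux, slow cooling, filtration
Reagents that add atoms: none
Why: Oxidative enolate dimerisation with iodine (α-iodination, then SN2 by a second enolate) is the classical way from deoxybenzoins to 2,3-diaryl-1,4-diketones; both new centres stay epimerisable, so base equilibration with crystallisation of the centrosymmetric isomer, expected to be the less soluble one (crystallisation-induced diastereomer transformation), should set the meso C2/C3 relationship.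

Step 4
Reactants: 8 meso-1,4-diketone
Product: 9 (2R,3S)-1,4-bis[4-(benzyloxy)phenyl]-2,3-bis[3,5-bis(tosyloxy)phenyl]butane-1,4-diol (mixture of carbinol epimers at C1/C4)
Conditions: NaBH4, CeCl3·7H2O, THF–MeOH, −20 → 0 °C
Reagents that add atoms: none
Why: Luche reduction works under almost neutral conditions, so the acidic C2/C3–H should not epimerise, and the carbinol configuration does not matter because both centres are ionised in step 7.

Step 5
Reactants: 1 5-bromoresorcinol
Product: 10 1,3-bis(benzyloxy)-5-bromobenzene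
Conditions: BnBr (2.2 equiv), K2CO3, DMF, 60 °C
Reagents that add atoms: benzyl bromide, BrCc1ccccc1
Why: Williamson ether synthesis on a phenol is routine and gives ring B with ethers that activate it for step 7 and fall only to hydrogenolysis.

Step 6
Reactants: 10 1,3-bis(benzyloxy)-5-bromobenzene; 11 4-vinylphenyl acetate
Product: 12 (E)-4-[3,5-bis(benzyloxy)styryl]phenyl acetate
Conditions: Pd(OAc)2 (2 mol %), P(o-tol)3, Et3N, DMF, 100 °C
Reagents that add atoms: none
Why: The Mizoroki–Heck reaction of aryl halides with 4-acetoxystyrene is a standard entry to (E)-stilbenes (syn insertion, syn β-hydride elimination), and the aryl acetate survives the amine base.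

Step 7
Reactants: 9 1,4-diol; 12 (E)-4-[3,5-bis(benzyloxy)styryl]phenyl acetate (two molecules incorporated)
Product: 13 meso-(1R,2S,3R,4S)-1,4-bis[4-(benzyloxy)phenyl]-1,4-bis{2,4-bis(benzyloxy)-6-[(E)-4-acetoxystyryl]phenyl}-2,3-bis[3,5-bis(tosyloxy)phenyl]butane
Conditions: 12 (4 equiv), Bi(OTf)3 (10 mol %), 4 Å MS, CH2Cl2, −20 → 0 °C
Reagents that add atoms: none
Why: In this Lewis-acid-catalysed Friedel–Crafts benzylation the 4-benzyloxybenzylic alcohols (or the tetrahydrofuran they form reversibly) ionise, the tosylated rings C cannot close the otherwise fast indane, the acetate keeps the alkene unreactive, and ring B should be attacked para to one ether oxygen next to the styryl group as in its halogenation; C1 and C4 are set by Felkin–Anh-type attack anti to the C2–C3 bond with C2–H next to ring A of the cation (A1,3 strain), which gives ring B anti to C3 and ring A anti to ring C, that is (1R*,2S*).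

Step 8
Reactants: 13 protected open tetramer
Product: 14 meso-(1R,2S,3R,4S)-1,4-bis[4-(benzyloxy)phenyl]-1,4-bis{2,4-bis(benzyloxy)-6-[(E)-4-hydroxystyryl]phenyl}-2,3-bis(3,5-dihydroxyphenyl)butane
Conditions: KOH, dioxane–H2O, 80 °C, Ar; then 1 M HCl
Reagents that add atoms: none
Why: Saponification (hydroxide at sulfur of the aryl sulfonates and at the acyl carbon of the acetates) frees exactly the six phenols that take part in step 9, while benzyl ethers, stilbenes and the non-acidic stereocentres are inert.

Step 9
Reactants: 14 open tetramer with free rings C and D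
Product: 16 hexa-O-benzyl target (rings A and B benzylated; butane C1–C4 R,S,R,S; furan on the ring C of C3 (2′S,3′S), furan on the ring C of C2 (2′R,3′R)), via bis(p-quinone methide) 15 (not isolated)
Conditions: Trametes versicolor laccase (added in portions), air, EtOAc/0.1 M NaOAc buffer pH 5.0 (1:1, vigorous stirring), 0.3 mM, 25 °C
Reagents that add atoms: none
Why: Proposed new method: laccase/O2 removes one electron and one proton from each 4-hydroxystyryl phenol, the phenoxyl radical carries high spin density on the alkene carbon bound to ring B, this carbon attacks the carbon of the free resorcinol ring C that is ortho to the chain and ortho/para to its hydroxyls, and the far more oxidisable adduct radical loses a second electron and a proton to give the rearomatised p-quinone methide 15, so the non-conjugated resorcinol serves as the nucleophilic partner and need not be oxidised itself. The closest known reaction types are the laccase-, peroxidase- or Fe(III)-mediated 8–10′ coupling of resveratrol to ε-viniferin and radical–nucleophile oxidative phenol cross-coupling; the twofold intramolecular version and the isolated resorcinol partner are new. Each eight-membered ring closes 8-exo-trig at the styryl carbon, and each dihydrobenzofuran then closes 5-exo-trig by 1,6-addition of the adjacent hydroxyl to the quinone methide carbon. C3′ is fixed by the tether, because ring C keeps its benzylic C–H in the ring plane (A1,3 strain), the chain leading to ring B then runs on one face only, the styryl carbon must arrive from that face and C2′ must lie in the ring plane beside the hydroxyl, while C2′ is set trans to the C3′ aryl group by the reversible, sterically governed oxa-Michael step, and the inversion symmetry of the core makes the second half the mirror image. The step needs closure on the 1,3-related ring C and not on the vicinal one: in the centrosymmetric backbone rotamer ring B can stack on the far ring C once C1–H points away from C3, which also places it anti to the near ring, whereas the seven-membered alternative needs ring B gauche to both C3 and the near ring or ring A eclipsed with the ortho-benzyloxy group of ring B, so the 2,6-disubstituted ring B with its retained ether is what disfavours it, an argument from conformation only. The benzyl ethers leave no other oxidisable or nucleophilic phenol, and high dilution with low radical concentration should keep bimolecular δ-viniferin-type coupling behind the unimolecular closure.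

Step 10
Reactants: 16 hexa-O-benzyl target
Product: 17 target CNP0224452.1
Conditions: H2 (1 atm), 10% Pd/C, EtOAc–MeOH, rt
Reagents that add atoms: none
Why: Catalytic hydrogenolysis of aryl benzyl ethers should be faster than cleavage of the hindered secondary C2′–O bond of a 2-aryl-2,3-dihydrobenzofuran, no alkene is left, and no stereocentre is touched.

Compound list
1 | 5-bromoresorcinol | Oc1cc(O)cc(Br)c1 | starting material
2 | 5-bromo-1,3-phenylene bis(4-methylbenzenesulfonate) | Cc1ccc(cc1)S(=O)(=O)Oc1cc(Br)cc(OS(=O)(=O)c2ccc(C)cc2)c1 | intermediate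
3 | 4′-benzyloxyacetophenone | CC(=O)c1ccc(OCc2ccccc2)cc1 | starting material
4 | 1-[4-(benzyloxy)phenyl]-2-[3,5-bis(tosyloxy)phenyl]ethanone | O=C(Cc1cc(OS(=O)(=O)c2ccc(C)cc2)cc(OS(=O)(=O)c2ccc(C)cc2)c1)c1ccc(OCc2ccccc2)cc1 | intermediate
5 | sodium (Z)-enolate of 4 | [Na+].[O-]/C(=C\c1cc(OS(=O)(=O)c2ccc(C)cc2)cc(OS(=O)(=O)c2ccc(C)cc2)c1)c1ccc(OCc2ccccc2)cc1 | intermediate
6 | 2-iodo derivative of 4 (racemic) | O=C(C(I)c1cc(OS(=O)(=O)c2ccc(C)cc2)cc(OS(=O)(=O)c2ccc(C)cc2)c1)c1ccc(OCc2ccccc2)cc1 | intermediate
7 | 1,4-diketone, dl/meso mixture | O=C(c1ccc(OCc2ccccc2)cc1)C(c1cc(OS(=O)(=O)c2ccc(C)cc2)cc(OS(=O)(=O)c2ccc(C)cc2)c1)C(c1cc(OS(=O)(=O)c2ccc(C)cc2)cc(OS(=O)(=O)c2ccc(C)cc2)c1)C(=O)c1ccc(OCc2ccccc2)cc1 | intermediate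
8 | meso-(2R,3S)-1,4-diketone | O=C(c1ccc(OCc2ccccc2)cc1)[C@@H](c1cc(OS(=O)(=O)c2ccc(C)cc2)cc(OS(=O)(=O)c2ccc(C)cc2)c1)[C@@H](c1cc(OS(=O)(=O)c2ccc(C)cc2)cc(OS(=O)(=O)c2ccc(C)cc2)c1)C(=O)c1ccc(OCc2ccccc2)cc1 | intermediate
9 | (2R,3S)-1,4-diol, C1/C4 epimer mixture | OC(c1ccc(OCc2ccccc2)cc1)[C@@H](c1cc(OS(=O)(=O)c2ccc(C)cc2)cc(OS(=O)(=O)c2ccc(C)cc2)c1)[C@@H](c1cc(OS(=O)(=O)c2ccc(C)cc2)cc(OS(=O)(=O)c2ccc(C)cc2)c1)C(O)c1ccc(OCc2ccccc2)cc1 | intermediate
10 | 1,3-bis(benzyloxy)-5-bromobenzene | Brc1cc(OCc2ccccc2)cc(OCc2ccccc2)c1 | intermediate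
11 | 4-vinylphenyl acetate | CC(=O)Oc1ccc(C=C)cc1 | starting material
12 | (E)-4-[3,5-bis(benzyloxy)styryl]phenyl acetate | CC(=O)Oc1ccc(/C=C/c2cc(OCc3ccccc3)cc(OCc3ccccc3)c2)cc1 | intermediate
13 | protected open tetramer, meso-(1R,2S,3R,4S) | c2ccccc2COc1ccc(cc1)[C@H](c1c(OCc2ccccc2)cc(OCc2ccccc2)cc1/C=C/c1ccc(OC(C)=O)cc1)[C@@H](c1cc(OS(=O)(=O)c2ccc(C)cc2)cc(OS(=O)(=O)c2ccc(C)cc2)c1)[C@@H](c1cc(OS(=O)(=O)c2ccc(C)cc2)cc(OS(=O)(=O)c2ccc(C)cc2)c1)[C@@H](c1ccc(OCc2ccccc2)cc1)c1c(OCc2ccccc2)cc(OCc2ccccc2)cc1/C=C/c1ccc(OC(C)=O)cc1 | intermediate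
14 | open tetramer with free rings C and D, meso-(1R,2S,3R,4S) | c2ccccc2COc1ccc(cc1)[C@H](c1c(OCc2ccccc2)cc(OCc2ccccc2)cc1/C=C/c1ccc(O)cc1)[C@@H](c1cc(O)cc(O)c1)[C@@H](c1cc(O)cc(O)c1)[C@@H](c1ccc(OCc2ccccc2)cc1)c1c(OCc2ccccc2)cc(OCc2ccccc2)cc1/C=C/c1ccc(O)cc1 | intermediate
15 | bis(p-quinone methide) with both eight-membered rings closed | c7ccccc7COc1ccc([C@@H]2c3c(OCc7ccccc7)cc(OCc7ccccc7)cc3[C@H](C=C7C=CC(=O)C=C7)c4c(O)cc(O)cc4[C@H]4[C@@H](c5ccc(OCc7ccccc7)cc5)c5c(OCc7ccccc7)cc(OCc7ccccc7)cc5[C@@H](C=C7C=CC(=O)C=C7)c6c(O)cc(O)cc6[C@H]24)cc1 | intermediate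
16 | hexa-O-benzyl target | c7ccccc7COc1ccc([C@@H]2c3c(OCc7ccccc7)cc(OCc7ccccc7)cc3[C@H]3c4c(cc(O)cc4[C@H]4[C@@H](c5ccc(OCc7ccccc7)cc5)c5c(OCc7ccccc7)cc(OCc7ccccc7)cc5[C@@H]5c6c(cc(O)cc6[C@H]24)O[C@H]5c2ccc(O)cc2)O[C@@H]3c2ccc(O)cc2)cc1 | intermediate
17 | CNP0224452.1 | Oc1ccc([C@@H]2c3c(O)cc(O)cc3[C@H]3c4c(cc(O)cc4[C@H]4[C@@H](c5ccc(O)cc5)c5c(O)cc(O)cc5[C@@H]5c6c(cc(O)cc6[C@H]24)O[C@H]5c2ccc(O)cc2)O[C@@H]3c2ccc(O)cc2)cc1 | target

Total steps: 10. Longest linear sequence: 8 (steps 1, 2, 3, 4, 7, 8, 9, 10).

Steps most likely to fail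

Step 9. The styryl radical may close on the vicinal ring C (seven-membered ring). It may instead couple between molecules in the δ-viniferin manner, or fail to engage the non-conjugated resorcinol at all. The fallback sets out from 14 and comes back at 16, and it replaces the radical C–C bond formation by two-electron chemistry of known types.
- Electrophilic bromination with NBS (2 equiv, THF, −78 °C) should hit the free resorcinol rings, by far the most reactive arenes, para to one hydroxyl and next to the chain, giving the bis(2-bromoresorcinol) F1.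
- A twofold intramolecular Mizoroki–Heck reaction (Pd(PtBu3)2, Cy2NMe, DMA, 100 °C, high dilution) would form the two C3′–aryl bonds and give the bis(arylidene) compound F2, a tautomer of 15.
- Catalytic TsOH would protonate the 4-hydroxystyrene units to the quinone methides, which close by the same oxa-Michael addition to 16.
- The ring size is then decided in the carbopalladation and can be checked at F2 before the furans are formed.

Step 7. The cation may lose the C2/C3 proton, which scrambles the meso centres. It may attack the alkene or the position between the two ether oxygens, or show poor facial selectivity at C1/C4. The fallback sets out from 9 and comes back at 14, and it brings in ring B without the alkene.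
- Friedel–Crafts benzylation of commercial 3,5-bis(benzyloxy)benzyl alcohol (large excess, same catalyst) would give the bis(hydroxymethyl) compound F3.
- MnO2 oxidation would give the dialdehyde F4.
- Horner–Wadsworth–Emmons olefination with diethyl 4-(tert-butyldimethylsilyloxy)benzylphosphonate/NaH would give the (E,E)-bis(silyl ether) F5.
- Under the conditions of step 8, F5 loses tosyl and silyl groups to give 14.

Step 10. The benzylic C2′–O bonds may be opened by hydrogenolysis, or the shielded ortho ethers of ring B may be cleaved incompletely. The fallback sets out from 14 and comes back at 17, and it moves the deprotection in front of the ring closure.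
- BCl3/pentamethylbenzene (CH2Cl2, −78 °C) leaves alkenes untouched and would give the free dodecaphenol F6.
- Oxidation of F6 with laccase/air in acetone–acetate buffer, as in step 9, would give 17 directly, at the price of more free phenols in the oxidation.

Further compounds
F1 | step 9 | dibromide of 14, Br on each ring C ortho to the chain and next to a hydroxyl | c2ccccc2COc1ccc(cc1)[C@H](c1c(OCc2ccccc2)cc(OCc2ccccc2)cc1/C=C/c1ccc(O)cc1)[C@@H](c1c(Br)c(O)cc(O)c1)[C@@H](c1c(Br)c(O)cc(O)c1)[C@@H](c1ccc(OCc2ccccc2)cc1)c1c(OCc2ccccc2)cc(OCc2ccccc2)cc1/C=C/c1ccc(O)cc1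
F2 | step 9 | bis[(E)-4-hydroxybenzylidene] compound with both eight-membered rings closed | c7ccccc7COc1ccc([C@@H]2c3c(OCc7ccccc7)cc(OCc7ccccc7)cc3/C(=C\c7ccc(O)cc7)c4c(O)cc(O)cc4[C@H]4[C@@H](c5ccc(OCc7ccccc7)cc5)c5c(OCc7ccccc7)cc(OCc7ccccc7)cc5/C(=C\c7ccc(O)cc7)c6c(O)cc(O)cc6[C@H]24)cc1
F3 | step 7 | analogue of 13 with CH2OH in place of each styryl arm | c2ccccc2COc1ccc(cc1)[C@H](c1c(OCc2ccccc2)cc(OCc2ccccc2)cc1CO)[C@@H](c1cc(OS(=O)(=O)c2ccc(C)cc2)cc(OS(=O)(=O)c2ccc(C)cc2)c1)[C@@H](c1cc(OS(=O)(=O)c2ccc(C)cc2)cc(OS(=O)(=O)c2ccc(C)cc2)c1)[C@@H](c1ccc(OCc2ccccc2)cc1)c1c(OCc2ccccc2)cc(OCc2ccccc2)cc1CO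
F4 | step 7 | corresponding dialdehyde | c2ccccc2COc1ccc(cc1)[C@H](c1c(OCc2ccccc2)cc(OCc2ccccc2)cc1C=O)[C@@H](c1cc(OS(=O)(=O)c2ccc(C)cc2)cc(OS(=O)(=O)c2ccc(C)cc2)c1)[C@@H](c1cc(OS(=O)(=O)c2ccc(C)cc2)cc(OS(=O)(=O)c2ccc(C)cc2)c1)[C@@H](c1ccc(OCc2ccccc2)cc1)c1c(OCc2ccccc2)cc(OCc2ccccc2)cc1C=O
F5 | step 7 | analogue of 13 with OTBS in place of OAc on rings D | c2ccccc2COc1ccc(cc1)[C@H](c1c(OCc2ccccc2)cc(OCc2ccccc2)cc1/C=C/c1ccc(O[Si](C)(C)C(C)(C)C)cc1)[C@@H](c1cc(OS(=O)(=O)c2ccc(C)cc2)cc(OS(=O)(=O)c2ccc(C)cc2)c1)[C@@H](c1cc(OS(=O)(=O)c2ccc(C)cc2)cc(OS(=O)(=O)c2ccc(C)cc2)c1)[C@@H](c1ccc(OCc2ccccc2)cc1)c1c(OCc2ccccc2)cc(OCc2ccccc2)cc1/C=C/c1ccc(O[Si](C)(C)C(C)(C)C)cc1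
F6 | step 10 | fully free open tetramer, meso-(1R,2S,3R,4S) | Oc1ccc(cc1)[C@H](c1c(O)cc(O)cc1/C=C/c1ccc(O)cc1)[C@@H](c1cc(O)cc(O)c1)[C@@H](c1cc(O)cc(O)c1)[C@@H](c1ccc(O)cc1)c1c(O)cc(O)cc1/C=C/c1ccc(O)cc1
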